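## Retrosynthetic overview

1. Endgame: O9 desilylation ⇐ CBS reduction of a C3 enone ⇐ oxidation ⇐ Nozaki–Hiyama–Kishi closure of the 14-membered carbocycle at C3–C4 (aldehyde plus E-vinyl iodide). This ring is formed second.
2. The seven-membered α-methylene lactone is formed first: the C16 acrylic acid opens an (11R,12R)-epoxide at C12 with inversion, and the freed C11–OH is acetylated.
3. C7=C8 (Z): Wittig reaction of a C8 α-silyloxy methyl ketone with the ylide of an (E)-4-iodopent-3-enyl phosphonium salt made from pent-3-yn-1-ol.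
4. C9–C12: methyl (R)-glycidate (C8–C10, sets C9) is opened by an E-alkenyl metal from Negishi carboalumination of a terminal alkyne; Shi epoxidation sets C11 and C12.
5. C1–C3 and C11–C17 with the C1 stereocentre come from (S)-limonene: C10 hydroxylation, ring ozonolysis, methyl ketone to alkyne.

Convention (one line): atom labels C1–C20 and the names from compound 26 on follow cembrane numbering of the target (ring C1–C14; C15(=C17H2)–C16 on C1; methyls C18, C19, C20 on C4, C8, C12); "3,4-seco" means the C3–C4 bond is not yet made.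

## Route

Step 1
Reactants: 1 (S)-limonene
Product: 4 (S)-limonen-10-ol, via 10-lithiolimonene 2 (not isolated), via allylboronate 3 (not isolated)
Conditions: n-BuLi, TMEDA, hexane, rt; B(OMe)3, THF, −78 °C; then H2O2, aq NaOH, 0 °C → rt
Reagents that add atoms: hydrogen peroxide, OO
Why: Allylic lithiation with n-BuLi·TMEDA takes a proton from the isopropenyl methyl (the 2-substituted allyl anion has two equivalent ends), and borylation/oxidation gives the primary allylic alcohol without touching the C1 stereocentre, which is taken from (S)-limonene.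

Step 2
Reactants: 4 (S)-limonen-10-ol
Product: 5 (S)-limonen-10-yl 4-methoxybenzyl ether
Conditions: NaH, 4-MeOC6H4CH2Cl, Bu4NI (cat.), THF–DMF, 0 °C → rt
Reagents that add atoms: 4-methoxybenzyl chloride, COc1ccc(CCl)cc1
Why: Williamson ether synthesis; the PMB ether withstands the bases, organometallics and epoxidation that follow and is removed later by DDQ.

Step 3
Reactants: 5 (S)-limonen-10-yl 4-methoxybenzyl ether
Product: 8 (5S)-7,7-dimethoxy-5-{3-[(4-methoxybenzyl)oxy]prop-1-en-2-yl}heptan-2-one, via ozonide 6 (not isolated), via keto aldehyde 7 (not isolated)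
Conditions: O3, CH2Cl2, −78 °C (Sudan Red 7B end point); PPh3, −78 °C → rt; then MeOH, HC(OMe)3, CeCl3·7H2O (cat.), rt
Reagents that add atoms: ozone, [O-][O+]=O; trimethyl orthoformate, COC(OC)OC
Why: Criegee ozonolysis cleaves the electron-rich trisubstituted ring alkene in preference to the 1,1-disubstituted allyl-ether alkene, and Luche-type chemoselective acetalisation protects only the aldehyde, so C3 is differentiated from the methyl ketone.

Step 4
Reactants: 8 keto acetal
Product: 10 1-[({2-[(3S)-1,1-dimethoxyhept-6-yn-3-yl]prop-2-en-1-yl}oxy)methyl]-4-methoxybenzene, via enol phosphate 9 (not isolated)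
Conditions: LiN(i-Pr)2 (1.1 equiv), THF, −78 °C; ClP(O)(OEt)2; then LiN(i-Pr)2 (2.3 equiv), −78 °C → rt; aq NH4Cl
Reagents that add atoms: none
Why: Negishi alkyne synthesis: kinetic enolisation at the methyl group, O-phosphorylation and base-induced elimination turn the methyl ketone into the terminal alkyne (the old methyl carbon becomes C11).

Step 5
Reactants: 10 terminal alkyne
Product: 12 (3S,6E)-alkenyl iodide, via alkenylalane 11 (not isolated)
Conditions: Me3Al (3 equiv), Cp2ZrCl2 (0.2 equiv), H2O (1 equiv), CH2Cl2, −25 °C; then I2, THF, −25 → 0 °C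
Reagents that add atoms: trimethylaluminium, C[Al](C)C; iodine, [I][I]
Why: Negishi zirconium-catalysed carboalumination adds Me–Al syn across the alkyne with the new methyl (C20) on the internal carbon, and iodinolysis with retention gives the E-alkenyl iodide, which fixes the 11E geometry needed for the epoxide.

Step 6
Reactants: 12 (3S,6E)-alkenyl iodide; 13 methyl (2R)-oxirane-2-carboxylate
Product: 15 methyl (2R,4E,8S)-2-hydroxy-10,10-dimethoxy-8-{3-[(4-methoxybenzyl)oxy]prop-1-en-2-yl}-5-methyldec-4-enoate, via alkenylmagnesium chloride 14 (not isolated)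
Conditions: i-PrMgCl·LiCl, THF, 25 °C; then CuI (10 mol%), 13, −40 °C; aq NH4Cl
Reagents that add atoms: none
Why: Iodine–magnesium exchange (alkene geometry retained) and copper-catalysed SN2 opening of the glycidate at its CH2 terminus form C10–C11; the C9 stereocentre (R) is carried over unchanged from methyl (R)-glycidate.

Step 7
Reactants: 15 α-hydroxy ester
Product: 16 methyl (2R,4E,8S)-2-[(tert-butyldimethylsilyl)oxy]-10,10-dimethoxy-8-{3-[(4-methoxybenzyl)oxy]prop-1-en-2-yl}-5-methyldec-4-enoate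
Conditions: TBSCl, imidazole, DMF, rt
Reagents that add atoms: tert-butyldimethylsilyl chloride, CC(C)(C)[Si](C)(C)Cl
Why: Imidazole-promoted silylation masks O9 as a bulky, poorly nucleophilic silyl ether that lasts until the final step.

Step 8
Reactants: 16 α-silyloxy ester
Product: 18 (3R,5E,9S)-3-[(tert-butyldimethylsilyl)oxy]-11,11-dimethoxy-9-{3-[(4-methoxybenzyl)oxy]prop-1-en-2-yl}-6-methylundec-5-en-2-one, via Weinreb amide 17 (not isolated)
Conditions: MeNH(OMe)·HCl, i-PrMgCl, THF, −20 °C; then MeMgBr, −20 → 0 °C; aq NH4Cl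
Reagents that add atoms: methylmagnesium bromide, C[Mg]Br
Why: Weinreb ketone synthesis in one flask: ClMgN(OMe)Me converts the ester into the Weinreb amide, whose magnesium chelate with MeMgBr collapses to the methyl ketone (C19 added) only on work-up, without epimerising C9.

Step 9
Reactants: 18 α-silyloxy methyl ketone
Product: 19 (11R,12R)-epoxy ketone
Conditions: Shi ketone from D-fructose (0.3 equiv), KHSO5 (as 2KHSO5·KHSO4·K2SO4), K2CO3, Bu4NHSO4 (cat.), MeCN–CH2(OMe)2–aq Na2B4O7 buffer, 0 °C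
Reagents that add atoms: potassium peroxymonosulfate, [K+].[O-]S(=O)(=O)OO
Why: Shi asymmetric epoxidation: the dioxirane of the D-fructose-derived ketone epoxidises the electron-rich E-trisubstituted alkene through a spiro transition state under reagent control to give the (11R,12R)-epoxide, leaving the allyl-ether alkene, and the basic medium keeps the acid-sensitive γ,δ-epoxy ketone intact.

Step 10
Reactants: 20 pent-3-yn-1-ol
Product: 22 (3E)-4-iodopent-3-en-1-ol, via zirconated alkoxide 21 (not isolated)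
Conditions: Cp2Zr(H)Cl (2.5 equiv), THF, rt → 50 °C; then I2, 0 °C
Reagents that add atoms: iodine, [I][I]
Why: Schwartz hydrozirconation (syn addition, zirconium equilibrating to the less hindered methyl-bearing carbon) followed by iodinolysis with retention gives the (E)-2-iodoalkene.

Step 11
Reactants: 22 (3E)-4-iodopent-3-en-1-ol
Product: 23 (2E)-2,5-diiodopent-2-ene
Conditions: I2, PPh3, imidazole, CH2Cl2, 0 °C → rt
Reagents that add atoms: iodine, [I][I]
Why: Appel-type (Garegg–Samuelsson) iodination of the primary alcohol; the vinyl iodide is inert.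

Step 12
Reactants: 23 (2E)-2,5-diiodopent-2-ene
Product: 24 [(3E)-4-iodopent-3-en-1-yl]triphenylphosphonium iodide
Conditions: PPh3, MeCN, 80 °C
Reagents that add atoms: triphenylphosphine, c1ccc(cc1)P(c1ccccc1)c1ccccc1
Why: SN2 quaternisation of PPh3 occurs only at the primary alkyl iodide.

Step 13
Reactants: 19 (11R,12R)-epoxy ketone; 24 phosphonium iodide
Product: 26 (1S,4E,7Z,9R,11R,12R)-seco-diene vinyl iodide, via ylide 25 (not isolated)
Conditions: 24, NaN(SiMe3)2, THF, −78 → 0 °C; then 19, −78 °C → rt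
Reagents that add atoms: none
Why: Wittig olefination: the non-stabilised ylide adds to the α-silyloxy methyl ketone so that the oxygen-bearing carbon ends cis to the ylide chain (Still's Z-selective olefination of α-alkoxy ketones), which sets 7Z, while the ylide carries the 4E vinyl iodide.

Step 14
Reactants: 26 PMB ether
Product: 27 allylic alcohol (16-ol)
Conditions: DDQ, CH2Cl2–pH 7 phosphate buffer, 0 °C
Reagents that add atoms: none
Why: Oxidative PMB cleavage by DDQ (hydride abstraction, hydrolysis of the oxocarbenium ion) under buffered conditions frees the allylic alcohol without opening the epoxide.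

Step 15
Reactants: 27 allylic alcohol
Product: 29 epoxy acrylic acid (16-oic acid), via enal 28 (not isolated)
Conditions: TEMPO (0.1 equiv), PhI(OAc)2, CH2Cl2, rt; then t-BuOH–H2O, 2-methylbut-2-ene, NaH2PO4, NaClO2, 0 °C → rt
Reagents that add atoms: sodium chlorite, [Na+].[O-]Cl=O
Why: TEMPO/PhI(OAc)2 oxidation to the enal and Pinnick oxidation (2-methylbut-2-ene scavenges HOCl) give the 2-substituted acrylic acid without touching the alkenes, the vinyl iodide or the epoxide.

Step 16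
Reactants: 29 epoxy acrylic acid
Product: 31 (12S)-11-acetoxy ε-lactone, via hydroxy lactone 30 (not isolated)
Conditions: CSA (5 mol%), CH2Cl2, 0 °C; then pyridine, Ac2O, DMAP (cat.), rt
Reagents that add atoms: acetic anhydride, CC(=O)OC(C)=O
Why: Acid-catalysed 7-exo epoxide opening: the carboxylic acid attacks the protonated epoxide at the tertiary carbon C12 with inversion (12R to 12S, C11 untouched) to close the α-methylene ε-lactone, and the freed C11 hydroxyl is acetylated in the same flask under DMAP catalysis.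

Step 17
Reactants: 31 acetoxy lactone dimethyl acetal
Product: 32 acetoxy lactone aldehyde
Conditions: PPTS (cat.), acetone–H2O, 45 °C
Reagents that add atoms: water, O
Why: Mild acid-catalysed acetal hydrolysis frees the C3 aldehyde; the lactone, acetate, secondary silyl ether and vinyl iodide tolerate PPTS.

Step 18
Reactants: 32 iodo aldehyde
Product: 33 macrocyclic allylic alcohol (C3 epimers)
Conditions: CrCl2 (10 equiv), NiCl2 (0.1 equiv), DMSO–THF, rt, 2 mM (slow addition)
Reagents that add atoms: none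
Why: Nozaki–Hiyama–Kishi macrocyclisation: nickel-catalysed activation of the vinyl iodide, transmetalation to chromium and aldehyde-selective addition at high dilution close the 14-membered ring at C3–C4 with retention of the 4E geometry; C3 forms as an epimer mixture that steps 19 and 20 converge.

Step 19
Reactants: 33 macrocyclic allylic alcohol
Product: 34 macrocyclic enone
Conditions: Dess–Martin periodinane, NaHCO3, CH2Cl2, 0 °C → rt
Reagents that add atoms: none
Why: Dess–Martin oxidation of the allylic alcohol gives the enone and erases the C3 mixture.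

Step 20
Reactants: 34 macrocyclic enone
Product: 35 (3S)-allylic alcohol silyl ether
Conditions: (R)-2-methyl-CBS-oxazaborolidine (0.3 equiv), catecholborane, toluene, −78 °C; MeOH quench
Reagents that add atoms: none
Why: Corey–Bakshi–Shibata reduction: with the alkenyl group as the large and CH2 as the small substituent, the (R)-oxazaborolidine directs 1,2-hydride delivery to give the (3S)-allylic alcohol under reagent control.

Step 21
Reactants: 35 (3S)-allylic alcohol silyl ether
Product: 36 target CNP0183491.1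
Conditions: HF·pyridine, pyridine, THF, 0 °C → rt
Reagents that add atoms: none
Why: Fluoride-mediated desilylation under buffered acidic conditions frees O9 without acetyl migration or conjugate addition to the methylene lactone.

## Compound list

1 | (S)-limonene, (4S)-1-methyl-4-(prop-1-en-2-yl)cyclohex-1-ene | CC1=CC[C@H](CC1)C(C)=C | starting material
2 | (S)-10-lithiolimonene, {2-[(1S)-4-methylcyclohex-3-en-1-yl]prop-2-en-1-yl}lithium | CC1=CC[C@H](CC1)C(=C)C[Li] | intermediate
3 | dimethyl {2-[(1S)-4-methylcyclohex-3-en-1-yl]prop-2-en-1-yl}boronate | CC1=CC[C@H](CC1)C(=C)CB(OC)OC | intermediate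
4 | (S)-limonen-10-ol, 2-[(1S)-4-methylcyclohex-3-en-1-yl]prop-2-en-1-ol | CC1=CC[C@H](CC1)C(=C)CO | intermediate
5 | 1-methoxy-4-[({2-[(1S)-4-methylcyclohex-3-en-1-yl]prop-2-en-1-yl}oxy)methyl]benzene | CC1=CC[C@H](CC1)C(=C)COCc1ccc(OC)cc1 | intermediate
6 | ozonide, (4S)-4-{3-[(4-methoxybenzyl)oxy]prop-1-en-2-yl}-1-methyl-7,8,9-trioxabicyclo[4.2.1]nonane (bridgehead epimers) | CC12CC[C@H](C(=C)COCc3ccc(OC)cc3)CC(OO1)O2 | intermediate
7 | (3S)-3-{3-[(4-methoxybenzyl)oxy]prop-1-en-2-yl}-6-oxoheptanal | CC(=O)CC[C@@H](CC=O)C(=C)COCc1ccc(OC)cc1 | intermediate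
8 | (5S)-7,7-dimethoxy-5-{3-[(4-methoxybenzyl)oxy]prop-1-en-2-yl}heptan-2-one | CC(=O)CC[C@@H](CC(OC)OC)C(=C)COCc1ccc(OC)cc1 | intermediate
9 | diethyl (5S)-7,7-dimethoxy-5-{3-[(4-methoxybenzyl)oxy]prop-1-en-2-yl}hept-1-en-2-yl phosphate | C=C(OP(=O)(OCC)OCC)CC[C@@H](CC(OC)OC)C(=C)COCc1ccc(OC)cc1 | intermediate
10 | 1-[({2-[(3S)-1,1-dimethoxyhept-6-yn-3-yl]prop-2-en-1-yl}oxy)methyl]-4-methoxybenzene | C#CCC[C@@H](CC(OC)OC)C(=C)COCc1ccc(OC)cc1 | intermediate
11 | [(1E,5S)-7,7-dimethoxy-5-{3-[(4-methoxybenzyl)oxy]prop-1-en-2-yl}-2-methylhept-1-en-1-yl]dimethylalumane | C[Al](C)/C=C(C)/CC[C@@H](CC(OC)OC)C(=C)COCc1ccc(OC)cc1 | intermediate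
12 | 1-[({2-[(3S,6E)-7-iodo-1,1-dimethoxy-6-methylhept-6-en-3-yl]prop-2-en-1-yl}oxy)methyl]-4-methoxybenzene | I/C=C(C)/CC[C@@H](CC(OC)OC)C(=C)COCc1ccc(OC)cc1 | intermediate
13 | methyl (2R)-oxirane-2-carboxylate (methyl (R)-glycidate) | COC(=O)[C@H]1CO1 | starting material
14 | chloro[(1E,5S)-7,7-dimethoxy-5-{3-[(4-methoxybenzyl)oxy]prop-1-en-2-yl}-2-methylhept-1-en-1-yl]magnesium | Cl[Mg]/C=C(C)/CC[C@@H](CC(OC)OC)C(=C)COCc1ccc(OC)cc1 | intermediate
15 | methyl (2R,4E,8S)-2-hydroxy-10,10-dimethoxy-8-{3-[(4-methoxybenzyl)oxy]prop-1-en-2-yl}-5-methyldec-4-enoate | COC(=O)[C@H](O)C/C=C(C)/CC[C@@H](CC(OC)OC)C(=C)COCc1ccc(OC)cc1 | intermediate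
16 | methyl (2R,4E,8S)-2-[(tert-butyldimethylsilyl)oxy]-10,10-dimethoxy-8-{3-[(4-methoxybenzyl)oxy]prop-1-en-2-yl}-5-methyldec-4-enoate | COC(=O)[C@H](O[Si](C)(C)C(C)(C)C)C/C=C(C)/CC[C@@H](CC(OC)OC)C(=C)COCc1ccc(OC)cc1 | intermediate
17 | (2R,4E,8S)-2-[(tert-butyldimethylsilyl)oxy]-N,10,10-trimethoxy-8-{3-[(4-methoxybenzyl)oxy]prop-1-en-2-yl}-N,5-dimethyldec-4-enamide | CON(C)C(=O)[C@H](O[Si](C)(C)C(C)(C)C)C/C=C(C)/CC[C@@H](CC(OC)OC)C(=C)COCc1ccc(OC)cc1 | intermediate
18 | (3R,5E,9S)-3-[(tert-butyldimethylsilyl)oxy]-11,11-dimethoxy-9-{3-[(4-methoxybenzyl)oxy]prop-1-en-2-yl}-6-methylundec-5-en-2-one | CC(=O)[C@H](O[Si](C)(C)C(C)(C)C)C/C=C(C)/CC[C@@H](CC(OC)OC)C(=C)COCc1ccc(OC)cc1 | intermediate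
19 | (3R)-3-[(tert-butyldimethylsilyl)oxy]-4-[(2R,3R)-3-{(3S)-5,5-dimethoxy-3-{3-[(4-methoxybenzyl)oxy]prop-1-en-2-yl}pentyl}-3-methyloxiran-2-yl]butan-2-one | CC(=O)[C@H](O[Si](C)(C)C(C)(C)C)C[C@H]1O[C@]1(C)CC[C@@H](CC(OC)OC)C(=C)COCc1ccc(OC)cc1 | intermediate
20 | pent-3-yn-1-ol | CC#CCCO | starting material
21 | C,O-bis(chlorozirconocene) derivative of (3E)-pent-3-en-1-ol (Zr on C4 and on O) | C/C(=C\CCO[Zr](Cl)(C1C=CC=C1)C1C=CC=C1)[Zr](Cl)(C1C=CC=C1)C1C=CC=C1 | intermediate
22 | (3E)-4-iodopent-3-en-1-ol | C/C(I)=C\CCO | intermediate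
23 | (2E)-2,5-diiodopent-2-ene | C/C(I)=C\CCI | intermediate
24 | [(3E)-4-iodopent-3-en-1-yl]triphenylphosphonium iodide | C/C(I)=C\CC[P+](c1ccccc1)(c1ccccc1)c1ccccc1.[I-] | intermediate
25 | [(3E)-4-iodopent-3-en-1-ylidene]triphenylphosphorane | C/C(I)=C\CC=P(c1ccccc1)(c1ccccc1)c1ccccc1 | intermediate
26 | (1S,4E,7Z,9R,11R,12R)-9-[(tert-butyldimethylsilyl)oxy]-11,12-epoxy-4-iodo-3,3-dimethoxy-16-[(4-methoxybenzyl)oxy]-3,4-secocembra-4,7,15(17)-triene | I/C(C)=C/C/C=C(/C)[C@H](O[Si](C)(C)C(C)(C)C)C[C@H]1O[C@]1(C)CC[C@@H](CC(OC)OC)C(=C)COCc1ccc(OC)cc1 | intermediate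
27 | (1S,4E,7Z,9R,11R,12R)-9-[(tert-butyldimethylsilyl)oxy]-11,12-epoxy-4-iodo-3,3-dimethoxy-3,4-secocembra-4,7,15(17)-trien-16-ol | I/C(C)=C/C/C=C(/C)[C@H](O[Si](C)(C)C(C)(C)C)C[C@H]1O[C@]1(C)CC[C@@H](CC(OC)OC)C(=C)CO | intermediate
28 | (1S,4E,7Z,9R,11R,12R)-9-[(tert-butyldimethylsilyl)oxy]-11,12-epoxy-4-iodo-3,3-dimethoxy-3,4-secocembra-4,7,15(17)-trien-16-al | I/C(C)=C/C/C=C(/C)[C@H](O[Si](C)(C)C(C)(C)C)C[C@H]1O[C@]1(C)CC[C@@H](CC(OC)OC)C(=C)C=O | intermediate
29 | (1S,4E,7Z,9R,11R,12R)-9-[(tert-butyldimethylsilyl)oxy]-11,12-epoxy-4-iodo-3,3-dimethoxy-3,4-secocembra-4,7,15(17)-trien-16-oic acid | I/C(C)=C/C/C=C(/C)[C@H](O[Si](C)(C)C(C)(C)C)C[C@H]1O[C@]1(C)CC[C@@H](CC(OC)OC)C(=C)C(=O)O | intermediate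
30 | (1S,4E,7Z,9R,11R,12S)-9-[(tert-butyldimethylsilyl)oxy]-11-hydroxy-4-iodo-3,3-dimethoxy-3,4-secocembra-4,7,15(17)-trien-16,12-olide | C=C1C(=O)O[C@@](C)(CC[C@H]1CC(OC)OC)[C@H](O)C[C@@H](O[Si](C)(C)C(C)(C)C)/C(C)=C\C/C=C(C)/I | intermediate
31 | (1S,4E,7Z,9R,11R,12S)-11-acetoxy-9-[(tert-butyldimethylsilyl)oxy]-4-iodo-3,3-dimethoxy-3,4-secocembra-4,7,15(17)-trien-16,12-olide | C=C1C(=O)O[C@@](C)(CC[C@H]1CC(OC)OC)[C@H](OC(C)=O)C[C@@H](O[Si](C)(C)C(C)(C)C)/C(C)=C\C/C=C(C)/I | intermediate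
32 | (1S,4E,7Z,9R,11R,12S)-11-acetoxy-9-[(tert-butyldimethylsilyl)oxy]-4-iodo-3-oxo-3,4-secocembra-4,7,15(17)-trien-16,12-olide | C=C1C(=O)O[C@@](C)(CC[C@H]1CC=O)[C@H](OC(C)=O)C[C@@H](O[Si](C)(C)C(C)(C)C)/C(C)=C\C/C=C(C)/I | intermediate
33 | (1S,4E,7Z,9R,11R,12S)-11-acetoxy-9-[(tert-butyldimethylsilyl)oxy]-3-hydroxycembra-4,7,15(17)-trien-16,12-olide (3R and 3S epimers) | C=C1C(=O)O[C@@]2(C)CC[C@H]1CC(O)/C(C)=C/C/C=C(/C)[C@H](O[Si](C)(C)C(C)(C)C)C[C@H]2OC(C)=O | intermediate
34 | (1S,4E,7Z,9R,11R,12S)-11-acetoxy-9-[(tert-butyldimethylsilyl)oxy]-3-oxocembra-4,7,15(17)-trien-16,12-olide | C=C1C(=O)O[C@@]2(C)CC[C@H]1CC(=O)/C(C)=C/C/C=C(/C)[C@H](O[Si](C)(C)C(C)(C)C)C[C@H]2OC(C)=O | intermediate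
35 | (1S,3S,4E,7Z,9R,11R,12S)-11-acetoxy-9-[(tert-butyldimethylsilyl)oxy]-3-hydroxycembra-4,7,15(17)-trien-16,12-olide | C=C1C(=O)O[C@@]2(C)CC[C@H]1C[C@H](O)/C(C)=C/C/C=C(/C)[C@H](O[Si](C)(C)C(C)(C)C)C[C@H]2OC(C)=O | intermediate
36 | (1S,3S,4E,7Z,9R,11R,12S)-11-acetoxy-3,9-dihydroxycembra-4,7,15(17)-trien-16,12-olide (CNP0183491.1) | C=C1C(=O)O[C@@]2(C)CC[C@H]1C[C@H](O)/C(C)=C/C/C=C(/C)[C@H](O)C[C@H]2OC(C)=O | target

## Step count and risks

Total step count: 21. Longest linear sequence: 18 steps (steps 1–9 and 13–21); steps 10–12 make the phosphonium salt 24.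

The three steps most likely to fail, each with one fallback:

Step 16 (lactonisation of 29). The 7-exo closure may be diverted if the C7=C8 alkene or the O9 silyl ether attacks the developing C12 cation. The fallback sets out from 29 and comes back at 32; it makes the tertiary ester by acylation and not by epoxide opening. Dilute aqueous HClO4 in THF at 0 °C opens the epoxide with water at C12 (inversion) and hydrolyses the acetal, giving (1S,4E,7Z,9R,11R,12S)-9-[(tert-butyldimethylsilyl)oxy]-11,12-dihydroxy-4-iodo-3-oxo-3,4-secocembra-4,7,15(17)-trien-16-oic acid F3. Ac2O/pyridine at 0 °C acetylates only the secondary hydroxyl and gives the 11-acetoxy-12-hydroxy acid F4. Yamaguchi lactonisation (2,4,6-trichlorobenzoyl chloride, Et3N, then DMAP, toluene, 80 °C, high dilution) then closes the seven-membered lactone on the tertiary hydroxyl and gives 32, so step 17 is not needed.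

Step 13 (Wittig reaction). The ylide may enolise ketone 19, or the Z:E ratio may be poor. The fallback sets out from 24 and 19 and comes back at 26; it is a stepwise Horner–Wittig olefination. Hot aqueous NaOH converts 24 into [(3E)-4-iodopent-3-en-1-yl]diphenylphosphine oxide F1 with loss of benzene. Its lithium derivative (LiN(i-Pr)2, THF, −78 °C) adds to 19, and the β-hydroxy phosphine oxide diastereomer that leads to the Z-alkene, adduct F2, is separated by chromatography. NaH in DMF then brings about stereospecific syn-elimination of diphenylphosphinate and gives 26.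

Step 20 (CBS reduction). The conformation of the 14-membered enone 34 may override the oxazaborolidine. The fallback sets out from 32 and comes back at 35; it sets C3 in the ring-closing step itself. The Nozaki–Hiyama–Kishi cyclisation is run with CrCl2 complexed by a chiral oxazoline–sulfonamide ligand (NiCl2 cocatalyst, Et3N, THF), so that the reagent selects the aldehyde face and steps 19 and 20 fall away. The ligand enantiomer that gives (3S) would have to be found by experiment. This fallback makes no compound outside the list, F0.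

Further compounds
F1 | step 13 | [(3E)-4-iodopent-3-en-1-yl]diphenylphosphine oxide | C/C(I)=C\CCP(=O)(c1ccccc1)c1ccccc1
F2 | step 13 | (1S,4E,9R,11R,12R)-9-[(tert-butyldimethylsilyl)oxy]-7-(diphenylphosphoryl)-11,12-epoxy-8-hydroxy-4-iodo-3,3-dimethoxy-16-[(4-methoxybenzyl)oxy]-3,4-secocembra-4,15(17)-diene (the 7,8-diastereomer that gives the Z-alkene) | C/C(I)=C\CC(P(=O)(c1ccccc1)c1ccccc1)C(C)(O)[C@H](O[Si](C)(C)C(C)(C)C)C[C@H]1O[C@]1(C)CC[C@@H](CC(OC)OC)C(=C)COCc1ccc(OC)cc1
F3 | step 16 | (1S,4E,7Z,9R,11R,12S)-9-[(tert-butyldimethylsilyl)oxy]-11,12-dihydroxy-4-iodo-3-oxo-3,4-secocembra-4,7,15(17)-trien-16-oic acid | OC(=O)C(=C)[C@H](CC=O)CC[C@](C)(O)[C@H](O)C[C@@H](O[Si](C)(C)C(C)(C)C)/C(C)=C\C/C=C(C)/I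
F4 | step 16 | (1S,4E,7Z,9R,11R,12S)-11-acetoxy-9-[(tert-butyldimethylsilyl)oxy]-12-hydroxy-4-iodo-3-oxo-3,4-secocembra-4,7,15(17)-trien-16-oic acid | OC(=O)C(=C)[C@H](CC=O)CC[C@](C)(O)[C@H](OC(C)=O)C[C@@H](O[Si](C)(C)C(C)(C)C)/C(C)=C\C/C=C(C)/I
F0 | step 20 | none | none
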